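The 14-membered carbocycle is opened at C6–C7 (carbocycle numbered from the isopropenyl-bearing C1 through the enoate C3=C4 to C14). The feature exploited is that the C6 ketone sits β to C8, the tertiary ether carbon of the oxolanone ring O–C8–C9–C10–C11: a C6≡C7 alkyne next to a C8 acetate is a masked C6-keto C7=C8 enone onto which the C11 hydroxyl can close. Ring-closing alkyne metathesis thus builds the macrocycle and stores both the C6 oxygen and the oxolanone in one operation. Its precursor is an acyclic diyne with two methyl-capped alkynes, C8 acetate, C11 silyl ether and free C10 and C13 ketones.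

Key step: step 14

Remark: C8 is erased in step 15 and reset in step 16, so it is made racemic on purpose (9–12 racemic, 26–31 pairs of C8 epimers, centre left undefined in their SMILES); the antipodes of BINAP (step 6) and Ipc2BCl (step 11) are assigned from the usual facial models of these reagents and are exchanged if a first run shows the opposite sense.

Remark: the acetate is installed on the small C7–C11 fragment and C10 stays a thioacetal until the step before ring closure, so that no base meets the β-acetoxy ketone or the β-silyloxy ketone.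

**Step 1**
Reactants: 1 tert-butyldimethyl(prop-2-yn-1-yloxy)silane; 2 N-methoxy-N-methylacetamide
Product: 4 5-[(tert-butyldimethylsilyl)oxy]pent-3-yn-2-one, via lithium acetylide 3 (not isolated)
Conditions: n-BuLi, THF, −78 °C; then 2, −78 → 0 °C; NH4Cl aq
Reagents that add atoms: none
Why: Acylation of a lithium acetylide with an N-methoxy-N-methylamide (Weinreb ketone synthesis) should stop at the ynone because the chelated tetrahedral adduct survives until work-up.

**Step 2**
Reactants: 4 5-[(tert-butyldimethylsilyl)oxy]pent-3-yn-2-one; 5 propane-1,3-dithiol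
Product: 7 1-[2-({[tert-butyl(dimethyl)silyl]oxy}methyl)-1,3-dithian-2-yl]propan-2-one, via vinyl sulfide 6 (not isolated)
Conditions: NaOMe, MeOH/CH2Cl2, −10 °C → rt
Reagents that add atoms: none
Why: Double thia-Michael addition of the dithiol to the ynone should place both sulfur atoms on the β-carbon (future C10) and give the β-keto-1,3-dithiane without any strong base.

**Step 3**
Reactants: 7 1-[2-({[tert-butyl(dimethyl)silyl]oxy}methyl)-1,3-dithian-2-yl]propan-2-one; 8 prop-1-yn-1-ylmagnesium bromide
Product: 10 1-[2-({[tert-butyl(dimethyl)silyl]oxy}methyl)-1,3-dithian-2-yl]-2-methylpent-3-yn-2-yl acetate (racemic), via magnesium alkoxide 9 (not isolated)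
Conditions: 8, LaCl3·2LiCl, THF, −78 → 0 °C; then Ac2O, DMAP, 0 °C → rt
Reagents that add atoms: acetic anhydride, CC(=O)OC(C)=O
Why: 1,2-Addition of the alkynyl Grignard reagent to the methyl ketone (the lanthanum salt suppresses enolisation and retro-thia-Michael loss) followed by O-acylation of the alkoxide in the same flask should give the tertiary propargylic acetate, whose C8 centre is formed racemic because it is erased later.

**Step 4**
Reactants: 10 1-[2-({[tert-butyl(dimethyl)silyl]oxy}methyl)-1,3-dithian-2-yl]-2-methylpent-3-yn-2-yl acetate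
Product: 11 1-[2-(hydroxymethyl)-1,3-dithian-2-yl]-2-methylpent-3-yn-2-yl acetate (racemic)
Conditions: HF·pyridine, pyridine, THF, 0 °C → rt
Reagents that add atoms: none
Why: Fluoride-mediated desilylation of the primary silyl ether under buffered acidic conditions should leave the tertiary acetate and the thioacetal untouched.

**Step 5**
Reactants: 11 1-[2-(hydroxymethyl)-1,3-dithian-2-yl]-2-methylpent-3-yn-2-yl acetate
Product: 12 1-(2-formyl-1,3-dithian-2-yl)-2-methylpent-3-yn-2-yl acetate (racemic; C7–C11 aldehyde with C10 masked)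
Conditions: SO3·pyridine, DMSO, iPr2NEt, CH2Cl2, 0 °C
Reagents that add atoms: none
Why: Parikh–Doering oxidation (activated dimethyl sulfoxide) should convert the neopentyl alcohol into the non-enolisable aldehyde without oxidising the thioacetal sulfur.

**Step 6**
Reactants: 13 5,6-dihydro-2H-pyran-2-one; 14 potassium trifluoro(prop-1-en-2-yl)borate
Product: 15 (4R)-4-(prop-1-en-2-yl)oxan-2-one
Conditions: [Rh(cod)2]BF4 (3 mol%), (R)-BINAP, Et3N, toluene/H2O, 60 °C
Reagents that add atoms: none
Why: Rhodium-catalysed asymmetric conjugate addition of the alkenylboron reagent (Hayashi–Miyaura type) should set C1 (R), since the BINAP-bound alkenylrhodium species distinguishes the two faces of the cyclic Z-configured acceptor.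

**Step 7**
Reactants: 15 (4R)-4-(prop-1-en-2-yl)oxan-2-one
Product: 17 (4R)-6-hydroxy-4-(prop-1-en-2-yl)hexan-2-one, via lithium lactolate 16 (not isolated)
Conditions: MeLi (1.05 equiv), THF, −78 °C; NH4Cl aq at −78 °C
Reagents that add atoms: methyllithium, [Li]C
Why: Mono-addition of methyllithium to the δ-lactone should stop at the methyl ketone because the tetrahedral lithium lactolate persists at low temperature and collapses only on quenching.

**Step 8**
Reactants: 17 (4R)-6-hydroxy-4-(prop-1-en-2-yl)hexan-2-one
Product: 18 (3R)-5-oxo-3-(prop-1-en-2-yl)hexanal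
Conditions: Dess–Martin periodinane, NaHCO3, CH2Cl2, 0 °C → rt; used at once
Reagents that add atoms: none
Why: Dess–Martin oxidation of the primary alcohol under buffered conditions should give the keto aldehyde, which is carried on directly to avoid intramolecular aldol reaction.

**Step 9**
Reactants: 19 methyl bis(2,2,2-trifluoroethyl)phosphonoacetate; 20 1-bromobut-2-yne
Product: 22 methyl 2-[bis(2,2,2-trifluoroethoxy)phosphoryl]hex-4-ynoate (racemic), via sodium phosphonate 21 (not isolated)
Conditions: NaH, THF, 0 °C; then 20, 0 °C → rt (19 in excess)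
Reagents that add atoms: none
Why: C-Alkylation (SN2) of the stabilised phosphonoacetate anion with the propargylic bromide should give the substituted phosphonate, and the excess of 19 limits double alkylation.

**Step 10**
Reactants: 22 methyl 2-[bis(2,2,2-trifluoroethoxy)phosphoryl]hex-4-ynoate; 18 (3R)-5-oxo-3-(prop-1-en-2-yl)hexanal
Product: 24 methyl (2Z,5R)-2-(but-2-yn-1-yl)-7-oxo-5-(prop-1-en-2-yl)oct-2-enoate, via potassium phosphonate 23 (not isolated)
Conditions: KN(SiMe3)2, 18-crown-6, THF, −78 °C; then 18
Reagents that add atoms: none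
Why: The Still–Gennari variant of the Horner–Wadsworth–Emmons olefination should give the Z-enoate (C2 cis to the ester) because the electron-poor trifluoroethyl phosphonate eliminates from the kinetic adduct, and the aldehyde reacts far faster than the methyl ketone.

**Step 11**
Reactants: 24 methyl (2Z,5R)-2-(but-2-yn-1-yl)-7-oxo-5-(prop-1-en-2-yl)oct-2-enoate; 12 1-(2-formyl-1,3-dithian-2-yl)-2-methylpent-3-yn-2-yl acetate
Product: 27 methyl (2Z,5R,9S)-9-{2-[2-(acetyloxy)-2-methylpent-3-yn-1-yl]-1,3-dithian-2-yl}-2-(but-2-yn-1-yl)-9-hydroxy-7-oxo-5-(prop-1-en-2-yl)non-2-enoate (both C8 epimers), via enol borinate 25 (not isolated), via boron aldolate 26 (not isolated)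
Conditions: (+)-Ipc2BCl, Et3N, Et2O, 0 °C; then 12, −78 → −20 °C; MeOH, pH 7 buffer, HN(CH2CH2OH)2 (non-oxidative work-up)
Reagents that add atoms: none
Why: In this diisopinocampheylboron-mediated aldol reaction of a methyl ketone the boron chloride/amine pair should enolise only the methyl side, and the isopinocampheyl ligands of the enol borinate are expected to direct attack to the Si face of the aldehyde in a cyclic transition state, which sets C11 (S).

**Step 12**
Reactants: 27 aldol adduct
Product: 28 methyl (2Z,5R,9S)-9-{2-[2-(acetyloxy)-2-methylpent-3-yn-1-yl]-1,3-dithian-2-yl}-2-(but-2-yn-1-yl)-7-oxo-5-(prop-1-en-2-yl)-9-[(triethylsilyl)oxy]non-2-enoate (both C8 epimers)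
Conditions: Et3SiOTf, 2,6-lutidine, CH2Cl2, −78 °C
Reagents that add atoms: triethylsilyl trifluoromethanesulfonate, CC[Si](CC)(CC)OS(=O)(=O)C(F)(F)F
Why: Silylation of the hindered secondary alcohol with the silyl triflate and a non-nucleophilic base at low temperature should be faster than enol silylation of the C13 ketone or β-elimination.

**Step 13**
Reactants: 28 triethylsilyl ether with C10 thioacetal
Product: 29 methyl (2Z,5R,9S)-12-(acetyloxy)-2-(but-2-yn-1-yl)-12-methyl-7,10-dioxo-5-(prop-1-en-2-yl)-9-[(triethylsilyl)oxy]pentadec-2-en-13-ynoate (acyclic diyne; both C8 epimers)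
Conditions: PhI(OCOCF3)2, CaCO3, MeCN/H2O, 0 °C
Reagents that add atoms: water, O
Why: Oxidative dethioacetalisation with the hypervalent iodine reagent should be fast at sulfur, the most nucleophilic site, and under carbonate buffering spare the alkynes, alkenes, silyl ether and acetate while revealing the C10 ketone.

**Step 14**
Reactants: 29 acyclic diyne
Product: 30 methyl (1Z,4R,8S)-11-(acetyloxy)-11-methyl-6,9-dioxo-4-(prop-1-en-2-yl)-8-[(triethylsilyl)oxy]cyclotetradec-1-en-12-yne-1-carboxylate (14-membered cycloalkyne; both C8 epimers)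
Conditions: [Mo(≡CC6H4-4-OMe)(OSiPh3)3] (15 mol%), 5 Å MS, toluene (0.002 M), rt → 60 °C
Reagents that add atoms: none
Why: The hexavalent molybdenum alkylidyne adds to each methyl-capped alkyne by [2+2] cycloaddition to a metallacyclobutadiene and cycloreverts, so that the ethylidyne ends are exchanged, C6 and C7 are joined, and but-2-yne is expelled and trapped in the sieves, which drives the closure forward. The closest known reaction type is ring-closing alkyne metathesis of methyl-capped α,ω-diynes to macrocyclic alkynes with molybdenum alkylidyne triphenylsilanolate catalysts. The 14-membered carbocycle is closed end to end by formation of the endocyclic C6≡C7 bond, a ring size that accommodates the linear alkyne without strain. No stereocentre is formed, and C1 and C11 are not touched because the medium is neutral and aprotic. The step needs alkyne-over-alkene and alkyne-over-carbonyl selectivity, which the alkylidyne supplies by its inertness to the isopropenyl and enoate alkenes, the two ketones, the two esters and the silyl ether, and ring-over-oligomer selectivity, which high dilution, removal of but-2-yne and the turn elements of the chain (Z-trisubstituted alkene, branched C1, fully substituted C8) should secure.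

**Step 15**
Reactants: 30 14-membered cycloalkyne
Product: 32 methyl (1Z,4R,8S)-11-methyl-6,9,13-trioxo-4-(prop-1-en-2-yl)-8-[(triethylsilyl)oxy]cyclotetradeca-1,11-diene-1-carboxylate (C7=C8 enone; E/Z mixture at this alkene), via allenyl acetate 31 (not isolated)
Conditions: Ph3PAuNTf2 (5 mol%), butan-2-one/H2O, rt
Reagents that add atoms: water, O
Why: Gold-catalysed 1,3-acyloxy shift ([3,3]-rearrangement) of the tertiary propargylic acetate to the allenyl acetate and hydrolysis of this enol ester by the water present (Meyer–Schuster-type transposition) should place the carbonyl at C6 and the alkene at C7=C8, and both C8 epimers converge because C8 ceases to be a stereocentre.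

**Step 16**
Reactants: 32 macrocyclic enone
Product: 34 methyl (1R,5Z,8R,12S)-1-methyl-3,10,13-trioxo-8-(prop-1-en-2-yl)-15-oxabicyclo[10.2.1]pentadec-5-ene-5-carboxylate (target), via hydroxy enone 33 (not isolated)
Conditions: HF·pyridine, pyridine, THF, 0 °C → rt
Reagents that add atoms: none
Why: Desilylation frees the C11 hydroxyl, which should add to C8 of the enone by a reversible, acid-promoted intramolecular oxa-Michael reaction (5-exo-trig) from either enone isomer, and since the macrocycle allows only the cis-bridged oxolanone the fixed C11 (S) centre sets C8 (R).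

**Compound list**

1 | tert-butyldimethyl(prop-2-yn-1-yloxy)silane | C#CCO[Si](C)(C)C(C)(C)C | starting material
2 | N-methoxy-N-methylacetamide | CC(=O)N(C)OC | starting material
3 | lithium acetylide of 1 | [Li]C#CCO[Si](C)(C)C(C)(C)C | intermediate (not isolated)
4 | 5-[(tert-butyldimethylsilyl)oxy]pent-3-yn-2-one | CC(=O)C#CCO[Si](C)(C)C(C)(C)C | intermediate
5 | propane-1,3-dithiol | SCCCS | starting material
6 | 4-[(3-sulfanylpropyl)sulfanyl]-5-[(tert-butyldimethylsilyl)oxy]pent-3-en-2-one (vinyl sulfide, alkene geometry undefined) | CC(=O)C=C(CO[Si](C)(C)C(C)(C)C)SCCCS | intermediate (not isolated)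
7 | 1-[2-({[tert-butyl(dimethyl)silyl]oxy}methyl)-1,3-dithian-2-yl]propan-2-one | CC(=O)CC1(CO[Si](C)(C)C(C)(C)C)SCCCS1 | intermediate
8 | prop-1-yn-1-ylmagnesium bromide | CC#C[Mg]Br | starting material
9 | bromomagnesium alkoxide of the tertiary propargylic alcohol (racemic) | CC#CC(C)(O[Mg]Br)CC1(CO[Si](C)(C)C(C)(C)C)SCCCS1 | intermediate (not isolated)
10 | 1-[2-({[tert-butyl(dimethyl)silyl]oxy}methyl)-1,3-dithian-2-yl]-2-methylpent-3-yn-2-yl acetate (racemic) | CC#CC(C)(OC(C)=O)CC1(CO[Si](C)(C)C(C)(C)C)SCCCS1 | intermediate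
11 | 1-[2-(hydroxymethyl)-1,3-dithian-2-yl]-2-methylpent-3-yn-2-yl acetate (racemic) | CC#CC(C)(OC(C)=O)CC1(CO)SCCCS1 | intermediate
12 | 1-(2-formyl-1,3-dithian-2-yl)-2-methylpent-3-yn-2-yl acetate (racemic) | CC#CC(C)(OC(C)=O)CC1(C=O)SCCCS1 | intermediate
13 | 5,6-dihydro-2H-pyran-2-one | O=C1C=CCCO1 | starting material
14 | potassium trifluoro(prop-1-en-2-yl)borate | C=C(C)[B-](F)(F)F.[K+] | starting material
15 | (4R)-4-(prop-1-en-2-yl)oxan-2-one | C=C(C)[C@H]1CC(=O)OCC1 | intermediate
16 | lithium (4R)-2-methyl-4-(prop-1-en-2-yl)oxan-2-olate (C2 undefined) | C=C(C)[C@H]1CC(C)(O[Li])OCC1 | intermediate (not isolated)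
17 | (4R)-6-hydroxy-4-(prop-1-en-2-yl)hexan-2-one | C=C(C)[C@H](CCO)CC(C)=O | intermediate
18 | (3R)-5-oxo-3-(prop-1-en-2-yl)hexanal | C=C(C)[C@H](CC=O)CC(C)=O | intermediate
19 | methyl bis(2,2,2-trifluoroethyl)phosphonoacetate | COC(=O)CP(=O)(OCC(F)(F)F)OCC(F)(F)F | starting material
20 | 1-bromobut-2-yne | CC#CCBr | starting material
21 | sodium salt of 19 | COC(=O)[CH-]P(=O)(OCC(F)(F)F)OCC(F)(F)F.[Na+] | intermediate (not isolated)
22 | methyl 2-[bis(2,2,2-trifluoroethoxy)phosphoryl]hex-4-ynoate (racemic) | COC(=O)C(CC#CC)P(=O)(OCC(F)(F)F)OCC(F)(F)F | intermediate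
23 | potassium salt of 22 | COC(=O)[C-](CC#CC)P(=O)(OCC(F)(F)F)OCC(F)(F)F.[K+] | intermediate (not isolated)
24 | methyl (2Z,5R)-2-(but-2-yn-1-yl)-7-oxo-5-(prop-1-en-2-yl)oct-2-enoate | CC#CC/C(C(=O)OC)=C/C[C@@H](C(C)=C)CC(C)=O | intermediate
25 | diisopinocampheylboron enolate of 24 (methyl-side enol borinate) | CC#CC/C(C(=O)OC)=C/C[C@@H](C(C)=C)CC(=C)OB([C@H]1C[C@H]2C[C@@H]([C@@H]1C)C2(C)C)[C@H]1C[C@H]2C[C@@H]([C@@H]1C)C2(C)C | intermediate (not isolated)
26 | C11 O-diisopinocampheylboryl aldolate (both C8 epimers) | CC#CC/C(C(=O)OC)=C/C[C@@H](C(C)=C)CC(=O)C[C@H](OB([C@H]2C[C@H]3C[C@@H]([C@@H]2C)C3(C)C)[C@H]2C[C@H]3C[C@@H]([C@@H]2C)C3(C)C)C1(CC(C)(OC(C)=O)C#CC)SCCCS1 | intermediate (not isolated)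
27 | methyl (2Z,5R,9S)-9-{2-[2-(acetyloxy)-2-methylpent-3-yn-1-yl]-1,3-dithian-2-yl}-2-(but-2-yn-1-yl)-9-hydroxy-7-oxo-5-(prop-1-en-2-yl)non-2-enoate (both C8 epimers) | CC#CC/C(C(=O)OC)=C/C[C@@H](C(C)=C)CC(=O)C[C@H](O)C1(CC(C)(OC(C)=O)C#CC)SCCCS1 | intermediate
28 | C11 triethylsilyl ether of 27 (both C8 epimers) | CC#CC/C(C(=O)OC)=C/C[C@@H](C(C)=C)CC(=O)C[C@H](O[Si](CC)(CC)CC)C1(CC(C)(OC(C)=O)C#CC)SCCCS1 | intermediate
29 | methyl (2Z,5R,9S)-12-(acetyloxy)-2-(but-2-yn-1-yl)-12-methyl-7,10-dioxo-5-(prop-1-en-2-yl)-9-[(triethylsilyl)oxy]pentadec-2-en-13-ynoate (both C8 epimers) | CC#CC/C(C(=O)OC)=C/C[C@@H](C(C)=C)CC(=O)C[C@H](O[Si](CC)(CC)CC)C(=O)CC(C)(OC(C)=O)C#CC | intermediate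
30 | methyl (1Z,4R,8S)-11-(acetyloxy)-11-methyl-6,9-dioxo-4-(prop-1-en-2-yl)-8-[(triethylsilyl)oxy]cyclotetradec-1-en-12-yne-1-carboxylate (both C8 epimers) | C1/C(C(=O)OC)=C/C[C@@H](C(C)=C)CC(=O)C[C@H](O[Si](CC)(CC)CC)C(=O)CC(C)(OC(C)=O)C#C1 | intermediate
31 | methyl (1Z,4R,8S)-13-(acetyloxy)-11-methyl-6,9-dioxo-4-(prop-1-en-2-yl)-8-[(triethylsilyl)oxy]cyclotetradeca-1,11,12-triene-1-carboxylate (allenyl acetate, allene axis undefined) | C1/C(C(=O)OC)=C/C[C@@H](C(C)=C)CC(=O)C[C@H](O[Si](CC)(CC)CC)C(=O)CC(C)=C=C1OC(C)=O | intermediate (not isolated)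
32 | methyl (1Z,4R,8S)-11-methyl-6,9,13-trioxo-4-(prop-1-en-2-yl)-8-[(triethylsilyl)oxy]cyclotetradeca-1,11-diene-1-carboxylate (11E/11Z mixture) | C1/C(C(=O)OC)=C/C[C@@H](C(C)=C)CC(=O)C[C@H](O[Si](CC)(CC)CC)C(=O)CC(C)=CC1=O | intermediate
33 | methyl (1Z,4R,8S)-8-hydroxy-11-methyl-6,9,13-trioxo-4-(prop-1-en-2-yl)cyclotetradeca-1,11-diene-1-carboxylate (11E/11Z mixture) | C1/C(C(=O)OC)=C/C[C@@H](C(C)=C)CC(=O)C[C@H](O)C(=O)CC(C)=CC1=O | intermediate (not isolated)
34 | methyl (1R,5Z,8R,12S)-1-methyl-3,10,13-trioxo-8-(prop-1-en-2-yl)-15-oxabicyclo[10.2.1]pentadec-5-ene-5-carboxylate | C=C(C)[C@@H]1C/C=C(\C(=O)OC)CC(=O)C[C@]2(C)CC(=O)[C@H](CC(=O)C1)O2 | target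

**Totals**

Total step count: 16. Longest linear sequence: 11 steps (steps 1–5 and 11–16, from compound 1).

**Steps most likely to fail**

Step 14. Ring closure may be outrun by oligomerisation, or the metallacycle may form so slowly at the alkyne beside the fully substituted C8 that acetic acid is lost across C8–C9 of the β-acetoxy ketone on warming over the sieves. The fallback closes the ring one stage earlier, before C10 is a ketone. It sets out from thioacetal 28, which is treated with the same molybdenum alkylidyne (5 Å MS, toluene, high dilution) to give the macrocyclic thioacetal F3. The sp3 C10 removes the eliminable β-acyloxy ketone and adds a further turn element. Thioethers are tolerated by catalysts of this type, and tolerance of the thioacetal is assumed by extension. F3 is then unmasked with PhI(OCOCF3)2 and CaCO3 in wet MeCN, and the route is rejoined at cycloalkyne 30.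

Step 11. The isopinocampheyl ligands may discriminate poorly between the faces of the hindered, α-quaternary aldehyde, giving a C11 mixture that is awkward to separate beside the C8 epimers. The fallback replaces enolate-centred control by a Lewis-acid-centred Mukaiyama aldol reaction. It sets out from ketone 24, which is converted with LiN(iPr)2 and Me3SiCl (THF, −78 °C) into the trimethylsilyl enol ether F1. F1 and aldehyde 12 are combined in EtCN at −78 °C with the B-butyl oxazaborolidinone derived from N-tosyltryptophan (enantiomer chosen for Si-face addition), which should give the silylated adduct F2. Dilute acid on work-up removes the trimethylsilyl group, and the route is rejoined at aldol adduct 27.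

Step 15. The gold-activated alkyne may be captured by the C10 carbonyl oxygen (5-exo) or by one of the alkenes before the acetate migrates. The fallback introduces the C6 oxygen by hydrometalation and oxidation instead of π-acid catalysis. It sets out from cycloalkyne 30: trans-hydrosilylation with HSi(OEt)3 and [Cp*Ru(MeCN)3]PF6 should place silicon on C6, distal to the oxygenated C8, to give the vinylsilane F4. Tamao–Fleming oxidation (H2O2, KF, KHCO3, THF/MeOH) converts F4 into the C6 ketone F5, a β-acetoxy ketone. Et3N in CH2Cl2 then eliminates acetic acid (E1cB), directly toward C7 or after isomerisation of the C8=C9 isomer through the shared dienol, and the route is rejoined at enone 32.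

**Further compounds**

F1 | step 11 | methyl (2Z,5R)-2-(but-2-yn-1-yl)-5-(prop-1-en-2-yl)-7-[(trimethylsilyl)oxy]octa-2,7-dienoate | CC#CC/C(C(=O)OC)=C/C[C@@H](C(C)=C)CC(=C)O[Si](C)(C)C
F2 | step 11 | C11 O-trimethylsilyl ether of aldol adduct 27 (both C8 epimers) | CC#CC/C(C(=O)OC)=C/C[C@@H](C(C)=C)CC(=O)C[C@H](O[Si](C)(C)C)C1(CC(C)(OC(C)=O)C#CC)SCCCS1
F3 | step 14 | 14-membered cycloalkyne with the 1,3-dithiane still at C10 (thioacetal analogue of 30; both C8 epimers) | C1/C(C(=O)OC)=C/C[C@@H](C(C)=C)CC(=O)C[C@H](O[Si](CC)(CC)CC)C2(SCCCS2)CC(C)(OC(C)=O)C#C1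
F4 | step 15 | C6 triethoxysilyl alkene from trans-hydrosilylation of 30 (silicon on C6 cis to C8; both C8 epimers) | C1/C(C(=O)OC)=C/C[C@@H](C(C)=C)CC(=O)C[C@H](O[Si](CC)(CC)CC)C(=O)CC(C)(OC(C)=O)/C=C1\[Si](OCC)(OCC)OCC
F5 | step 15 | methyl (1Z,4R,8S)-11-(acetyloxy)-11-methyl-6,9,13-trioxo-4-(prop-1-en-2-yl)-8-[(triethylsilyl)oxy]cyclotetradec-1-ene-1-carboxylate (both C8 epimers) | C1/C(C(=O)OC)=C/C[C@@H](C(C)=C)CC(=O)C[C@H](O[Si](CC)(CC)CC)C(=O)CC(C)(OC(C)=O)CC1=O
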